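Readings and results were generated by integration from invented constants, noise included.

**The ratio.** In a repeat I watch the ratio of left-handed product to right-handed product, taken against what each substrate has lost.

| flask | left-handed substrate | right-handed substrate | solid reagent | free catalyst | remark | time |
|---|---|---|---|---|---|---|
| spring | 1.7 M | 1.7 M | 0.32 equiv | 15 mol% (in portions, 2) | run made earlier; portions every 20 min |  |
| noon | 1.7 M | 1.7 M | 0.47 equiv | 15 mol% (in portions, 2) | run made earlier; portions every 20 min |  |
| dusk | 1.7 M | 1.7 M | 0.44 equiv | 15 mol% (in portions, 2) | run made earlier; portions every 20 min |  |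
| north-west | 1.7 M | 1.7 M | 0.400 equiv | 15 mol% | everything together at the start | 60 min |
| west | 1.7 M | 1.7 M | 0.600 equiv | 15 mol% (in portions, 2) | the portions of free catalyst follow each other after 20 min, the first at the start | 40 min |

| run | time / min | left-handed product / % | right-handed product / % |
|---|---|---|---|
| spring | 3.00 | 1.7 | 0.1 |
| spring | 6.00 | 3.8 | 0.9 |
| spring | 12.0 | 6.4 | 1.3 |
| spring | 20.0 | 7.4 | 1.5 |
| spring | 40.0 | 8.1 | 1.6 |
| noon | 3.00 | 1.6 | 0 |
| noon | 6.00 | 4.9 | 1.0 |
| noon | 12.0 | 9.8 | 2.0 |
| noon | 20.0 | 11.3 | 1.7 |
| noon | 40.0 | 12.4 | 1.9 |
| dusk | 4.00 | 2.3 | 0.9 |
| dusk | 10.0 | 8.3 | 1.9 |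
| dusk | 20.0 | 11.0 | 2.4 |
| dusk | 30.0 | 11.4 | 2.6 |
| dusk | 40.0 | 10.7 | 1.8 |

(readings scatter by 0.3 percentage points)

- free catalyst is single-handed; left-handed substrate and right-handed substrate are mirror images of each other, charged as a racemate, each of them at the stated concentration
- solid reagent is a solid; its amount is given per volume of the solution
- steps thought possible: free catalyst + left-handed substrate <-> catalyst intermediate A; free catalyst + right-handed substrate <-> catalyst intermediate B; coupling partner + catalyst intermediate A -> free catalyst + left-handed product; coupling partner + catalyst intermediate B -> free catalyst + right-handed product; coupling partner -> decomposed reagent; solid reagent <-> coupling partner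
- at the start none of the solid reagent is in solution

* the winner by share of left-handed product in all that became left-handed product or right-handed product; "neither" if no more than 2 percentage points parts them (north-west / west / neither)
* share of left-handed product in all that became left-handed product or right-handed product, north-west
* share of left-handed product in all that became left-handed product or right-handed product, west

**The measure.** With P the left-handed product and Q the right-handed product, as fractions of both substrates charged, I use the selectivity factor s, the logarithm of the fraction of left-handed substrate remaining over the logarithm of the fraction of right-handed substrate remaining: s = ln(1 − 2P)/ln(1 − 2Q). The readings at 40.0 min give 5.43 for spring, 6.57 for dusk and 7.36 for noon. Each reading carries a scatter of 0.3 percentage points, which weighs heavily on spring's right-handed product of 1.6%, so I treat this spread as scatter.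

**Upper bound.** If s holds and no substrate has yet been lost, the share is s/(s + 1), and noon's s gives 88.0% as my estimate of the upper end.

**Lower bound.** I take spring's s, let every equivalent of solid reagent reach product, and use the rate ratio at half the depletion. That gives 82.3% for north-west and 81.0% for west. I give both flasks the same s, and these lower ends lie 1.3 points apart, under the margin of 2 points, so I expect no winner.

**The forecast.** It says neither, with 84% for north-west and 84% for west: “Treated as a kinetic resolution, this gives s≈5–7”. Both values lie inside my brackets.

**The flask.** North-west gives 82.6% and west 82.1%, so the winner is neither, and both stand above their lower bounds.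

    free catalyst + left-handed substrate ⇌ catalyst intermediate A (K = 0.230 M⁻¹, k = 7.80 M⁻¹ min⁻¹)
    free catalyst + right-handed substrate ⇌ catalyst intermediate B (K = 0.221 M⁻¹, k = 56.2 M⁻¹ min⁻¹)
    coupling partner + catalyst intermediate A → free catalyst + left-handed product (k = 3.52 M⁻¹ min⁻¹)
    coupling partner + catalyst intermediate B → free catalyst + right-handed product (k = 0.674 M⁻¹ min⁻¹)
    coupling partner → decomposed reagent (k = 0.0713 min⁻¹)
    solid reagent ⇌ coupling partner, rate k6*(cs6 - [coupling partner]) while solid is left; crystals form when [coupling partner] > cs6 (solubility = 1.60 M, k = 0.109 min⁻¹)

**The reason.** West keeps its share because catalyst intermediate B goes back to free catalyst and right-handed substrate: without that back reaction, the share falls from 82.1% to 0.656%. Applied to west's 3.22% of right-handed product, spring's s of 5.43 gives a share of 82.5%. The neighbour with 1.50 equiv of solid reagent holds 9.96% of right-handed product at 40.0 min, for which the same s gives 77.9%, and its share stands at 77.4%.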